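## Retrosynthetic overview

1. The target comes from its deca-O-benzyl ether. The central E-stilbene is cut into a west aryl aldehyde and an east arylacetic acid, joined by an intermolecular aldol addition of the acid dianion and then decarboxylative dehydration.
2. The west aldehyde comes from ionic hydrogenation at C8b, after aryl addition to a seven-membered ketone. That ketone comes from Friedel–Crafts closure of the seven-membered ring on the diol of a benzylated ε-viniferin.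
3. Both halves come from one building block, a (2S,3S)-4-bromo-2,3-diaryl-2,3-dihydrobenzofuran, made by enantioselective rhodium-carbene C–H insertion and C2 epimerisation.
4. Ring order: dihydrofuran (made once, used twice), then the seven-membered carbocycle (west half only), then union of the halves, then debenzylation.

Assumption: Rh2(S-PTAD)4 is taken as the catalyst antipode that gives the 3S centre in step 8; if a trial shows the opposite sense, Rh2(R-PTAD)4 is used with no other change.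

Locants: ring A is the 3,5-dioxygenated aryl on C3 of the dihydrobenzofuran and ring B is its benzo ring. In the west tetracycle, C7a/C8a are C2/C3 of the dihydrofuran, C7b is the aryl-bearing sp3 carbon of the seven-membered ring and C8b is the other one.

## Route

Step 1
Reactants: 1 5-bromobenzene-1,3-diol
Product: 2 1,3-bis(benzyloxy)-5-bromobenzene
Conditions: BnBr (2.2 equiv), K2CO3, DMF, 60 °C
Reagents that add atoms: benzyl bromide, BrCc1ccccc1
Why: Williamson etherification of both phenols, no stereocentre involved.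

Step 2
Reactants: 2 1,3-bis(benzyloxy)-5-bromobenzene
Product: 3 2,4-bis(benzyloxy)-6-bromobenzaldehyde
Conditions: POCl3, DMF, 80 °C; aq NaOAc
Reagents that add atoms: N,N-dimethylformamide, CN(C)C=O; water, O
Why: Vilsmeier–Haack formylation goes ortho/para to the two ether groups at the position next to bromine, not the crowded one between the ethers.

Step 3
Reactants: 3 2,4-bis(benzyloxy)-6-bromobenzaldehyde
Product: 4 4-(benzyloxy)-2-bromo-6-hydroxybenzaldehyde
Conditions: BCl3 (1.1 equiv), CH2Cl2, -78 to -20 °C; H2O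
Reagents that add atoms: none
Why: Chelation-controlled dealkylation, because BCl3 bound between the formyl oxygen and the ortho ether oxygen cleaves only the ortho benzyl ether.

Step 4
Reactants: 4 4-(benzyloxy)-2-bromo-6-hydroxybenzaldehyde; 5 1-(benzyloxy)-4-(chloromethyl)benzene
Product: 6 4-(benzyloxy)-2-{[4-(benzyloxy)phenyl]methoxy}-6-bromobenzaldehyde
Conditions: K2CO3, KI (cat.), DMF, 60 °C
Reagents that add atoms: none
Why: Williamson etherification installs the 4-(benzyloxy)benzyl ether whose CH2 later becomes C2 of the dihydrofuran.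

Step 5
Reactants: 6 4-(benzyloxy)-2-{[4-(benzyloxy)phenyl]methoxy}-6-bromobenzaldehyde; 2 1,3-bis(benzyloxy)-5-bromobenzene
Product: 8 racemic [4-(benzyloxy)-2-{[4-(benzyloxy)phenyl]methoxy}-6-bromophenyl][3,5-bis(benzyloxy)phenyl]methanol, via arylmagnesium bromide 7 (not isolated)
Conditions: 2, Mg, THF, reflux; then 6, 0 °C; aq NH4Cl
Reagents that add atoms: none
Why: Grignard 1,2-addition brings in ring A, and the racemic carbinol centre is removed in the next step.

Step 6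
Reactants: 8 racemic diarylmethanol
Product: 9 [4-(benzyloxy)-2-{[4-(benzyloxy)phenyl]methoxy}-6-bromophenyl][3,5-bis(benzyloxy)phenyl]methanone
Conditions: Dess–Martin periodinane, CH2Cl2, rt
Reagents that add atoms: none
Why: Dess–Martin oxidation of a bis-benzylic alcohol to the diaryl ketone under neutral conditions.

Step 7
Reactants: 9 diaryl ketone
Product: 10 hydrazone of 9 (E/Z mixture)
Conditions: N2H4·H2O (10 equiv), AcOH (cat.), n-BuOH, 110 °C
Reagents that add atoms: hydrazine, NN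
Why: Hydrazone condensation, forced with excess hydrazine and heat because the ketone carries two ortho substituents.

Step 8
Reactants: 10 hydrazone of 9
Product: 12 (2R,3S)-cis-6-(benzyloxy)-2-[4-(benzyloxy)phenyl]-3-[3,5-bis(benzyloxy)phenyl]-4-bromo-2,3-dihydro-1-benzofuran, via diaryldiazomethane 11 (not isolated)
Conditions: MnO2, CH2Cl2, 0 °C; filter; Rh2(S-PTAD)4 (1 mol%), CH2Cl2, 0 °C
Reagents that add atoms: none
Why: Hydrazone dehydrogenation gives the donor/donor diazo compound, and the chiral dirhodium carbene undergoes intramolecular C–H insertion into the activated ArCH2–O bond, forming C2–C3 cis with C3 set S by the catalyst.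

Step 9
Reactants: 12 (2R,3S)-cis-dihydrobenzofuran
Product: 13 (2S,3S)-trans-6-(benzyloxy)-2-[4-(benzyloxy)phenyl]-3-[3,5-bis(benzyloxy)phenyl]-4-bromo-2,3-dihydro-1-benzofuran
Conditions: CF3CO2H (2 equiv), CH2Cl2, 0 °C to rt
Reagents that add atoms: none
Why: Acid-catalysed epimerisation by reversible ionisation of the C2–O bond (4-alkoxybenzylic cation) and reclosure inverts only C2 to the more stable trans isomer, leaving C3 untouched.

Step 10
Reactants: 14 4-(benzyloxy)benzaldehyde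
Product: 15 1-(benzyloxy)-4-ethenylbenzene
Conditions: Ph3PCH3Br, KOt-Bu, THF, 0 °C to rt
Reagents that add atoms: methyltriphenylphosphonium bromide, C[P+](c1ccccc1)(c1ccccc1)c1ccccc1.[Br-]
Why: Wittig methylenation of a non-enolisable aryl aldehyde.

Step 11
Reactants: 13 (2S,3S)-trans-bromide; 15 1-(benzyloxy)-4-ethenylbenzene
Product: 16 (2S,3S)-6-(benzyloxy)-2-[4-(benzyloxy)phenyl]-3-[3,5-bis(benzyloxy)phenyl]-4-{(E)-2-[4-(benzyloxy)phenyl]ethenyl}-2,3-dihydro-1-benzofuran (penta-O-benzyl-ε-viniferin)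
Conditions: Pd2(dba)3 (2.5 mol%), P(t-Bu)3·HBF4 (10 mol%), Cy2NMe, dioxane, 90 °C
Reagents that add atoms: none
Why: Mizoroki–Heck coupling, where syn insertion and syn β-hydride elimination give the E-stilbene.

Step 12
Reactants: 16 penta-O-benzyl-ε-viniferin
Product: 17 threo-1-[(2S,3S)-dihydrobenzofuran-4-yl]-2-[4-(benzyloxy)phenyl]ethane-1,2-diol (both facial isomers)
Conditions: K2OsO4·2H2O (2 mol%), NMO, acetone/H2O, rt
Reagents that add atoms: N-methylmorpholine N-oxide, C[N+]1([O-])CCOCC1; water, O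
Why: Upjohn syn-dihydroxylation, and the facial mixture is harmless because one carbinol is ionised in step 13 and the other is oxidised in step 14.

Step 13
Reactants: 17 threo-diol
Product: 18 (7aS,8aS,7bS)-penta-O-benzylampelopsin A-type alcohol (seven-membered ring closed from C7b to ring A; free 8b-OH, both epimers)
Conditions: BF3·OEt2 (20 mol%), CH2Cl2, -40 °C
Reagents that add atoms: none
Why: Intramolecular Friedel–Crafts alkylation, in which only the 4-alkoxybenzylic hydroxyl ionises and ring A captures the cation on the face that leaves the C7b aryl pseudo-equatorial and trans to C7a (the sense of acid-induced ampelopsin-type closures), setting C7b as S.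

Step 14
Reactants: 18 8b-alcohol
Product: 19 (7aS,8aS,7bS)-8b-ketone of 18
Conditions: Dess–Martin periodinane, CH2Cl2, rt
Reagents that add atoms: none
Why: Dess–Martin oxidation merges both 8b epimers into one ketone, with C7b already in its thermodynamically preferred configuration.

Step 15
Reactants: 20 2,4-dibromophenol
Product: 21 1-(benzyloxy)-2,4-dibromobenzene
Conditions: BnBr, K2CO3, DMF, rt
Reagents that add atoms: benzyl bromide, BrCc1ccccc1
Why: Williamson etherification.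

Step 16
Reactants: 21 1-(benzyloxy)-2,4-dibromobenzene; 19 8b-ketone
Product: 24 8b-[2-(benzyloxy)-5-bromophenyl]-8b-hydroxy tetracycle (7aS,8aS,7bS; 8b not assigned), via aryllithium 22 (not isolated), via arylcerium dichloride 23 (not isolated)
Conditions: 21, n-BuLi, THF, -78 °C; CeCl3, -78 °C; then 19, -78 to -40 °C; aq NH4Cl
Reagents that add atoms: none
Why: Halogen–lithium exchange occurs ortho to the ether oxygen, and the weakly basic organocerium (Imamoto-type 1,2-addition) adds to the enolisable ketone instead of deprotonating it, the carbinol configuration being irrelevant.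

Step 17
Reactants: 24 tertiary 8b-alcohol
Product: 25 (7aS,8aS,7bS,8bS)-8b-[2-(benzyloxy)-5-bromophenyl] tetracycle (8b-H cis to 7b-H)
Conditions: Et3SiH (5 equiv), CF3CO2H (5 equiv), CH2Cl2, -40 to 0 °C
Reagents that add atoms: none
Why: Ionic hydrogenation, in which the tertiary bis-benzylic cation takes hydride from Et3SiH anti to the neighbouring C7b aryl (held pseudo-axial by A(1,2) strain against the new aryl), giving the cis-diaryl arrangement and C8b as S.

Step 18
Reactants: 25 west aryl bromide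
Product: 27 4-(benzyloxy)-3-[(7aS,8aS,7bS,8bS)-tetracycl-8b-yl]benzaldehyde (west aldehyde), via aryllithium 26 (not isolated)
Conditions: n-BuLi, THF, -78 °C; DMF; aq NH4Cl
Reagents that add atoms: N,N-dimethylformamide, CN(C)C=O
Why: Halogen–lithium exchange followed by Bouveault formylation, faster at -78 °C than any benzylic deprotonation.

Step 19
Reactants: 13 (2S,3S)-trans-bromide
Product: 28 ethyl 2-[(2S,3S)-6-(benzyloxy)-2-[4-(benzyloxy)phenyl]-3-[3,5-bis(benzyloxy)phenyl]-2,3-dihydro-1-benzofuran-4-yl]acetate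
Conditions: BrCH2CO2Et, Zn, THF; then 13, Pd(dba)2 (5 mol%), XPhos (10 mol%), THF, 65 °C
Reagents that add atoms: ethyl bromoacetate, CCOC(=O)CBr
Why: Palladium-catalysed Negishi-type coupling of the Reformatsky reagent with the aryl bromide under nearly neutral conditions that leave both stereocentres alone.

Step 20
Reactants: 28 ethyl arylacetate
Product: 29 2-[(2S,3S)-6-(benzyloxy)-2-[4-(benzyloxy)phenyl]-3-[3,5-bis(benzyloxy)phenyl]-2,3-dihydro-1-benzofuran-4-yl]acetic acid (east acid)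
Conditions: LiOH, THF/MeOH/H2O, 40 °C; 1 M HCl to pH 3
Reagents that add atoms: LiOH, [Li+].[OH-]
Why: Ester saponification under base, to which the benzyl ethers and the trans-dihydrofuran are inert.

Step 21
Reactants: 29 east acid; 27 west aldehyde
Product: 31 anti-3-hydroxy-2,3-diarylpropanoic acid joining both halves, via dilithium enediolate 30 (not isolated)
Conditions: 29, LiN(i-Pr)2 (2.1 equiv), THF, 0 °C; then 27, -78 to 0 °C; 1 M HCl
Reagents that add atoms: none
Why: Intermolecular Ivanov-type aldol addition of the arylacetic acid dianion to the non-enolisable aldehyde through a Zimmerman–Traxler chair gives mainly the anti adduct, and both new centres become sp2 in the next step.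

Step 22
Reactants: 31 anti-β-hydroxy acid
Product: 33 deca-O-benzyl derivative of the target, via trans-β-lactone 32 (not isolated)
Conditions: PhSO2Cl, pyridine, 0 °C; then 60 °C
Reagents that add atoms: none
Why: β-Lactonisation by carboxyl activation followed by stereospecific thermal decarboxylation ([2+2] cycloreversion) of the trans-lactone gives the E-stilbene, and the 4-alkoxyphenyl-stabilised zwitterion sends any cis-lactone to the same alkene.

Step 23
Reactants: 33 deca-O-benzyl derivative of the target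
Product: 34 target
Conditions: BCl3 (30 equiv), C6HMe5 (30 equiv), CH2Cl2, -78 °C; MeOH quench
Reagents that add atoms: none
Why: Lewis-acid debenzylation with pentamethylbenzene as benzyl-cation scavenger removes all ten benzyl ethers at low temperature without hydrogenation, sparing the stilbene and the benzylic C–O bonds.

## Compound list

1 | 5-bromobenzene-1,3-diol | Oc1cc(O)cc(Br)c1 | starting material
2 | 1,3-bis(benzyloxy)-5-bromobenzene | Brc1cc(OCc2ccccc2)cc(OCc2ccccc2)c1 | intermediate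
3 | 2,4-bis(benzyloxy)-6-bromobenzaldehyde | O=Cc1c(Br)cc(OCc2ccccc2)cc1OCc1ccccc1 | intermediate
4 | 4-(benzyloxy)-2-bromo-6-hydroxybenzaldehyde | O=Cc1c(Br)cc(OCc2ccccc2)cc1O | intermediate
5 | 1-(benzyloxy)-4-(chloromethyl)benzene | ClCc1ccc(OCc2ccccc2)cc1 | starting material
6 | 4-(benzyloxy)-2-{[4-(benzyloxy)phenyl]methoxy}-6-bromobenzaldehyde | O=Cc1c(Br)cc(OCc2ccccc2)cc1OCc1ccc(OCc2ccccc2)cc1 | intermediate
7 | [3,5-bis(benzyloxy)phenyl]magnesium bromide | Br[Mg]c1cc(OCc2ccccc2)cc(OCc2ccccc2)c1 | intermediate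
8 | racemic [4-(benzyloxy)-2-{[4-(benzyloxy)phenyl]methoxy}-6-bromophenyl][3,5-bis(benzyloxy)phenyl]methanol | OC(c1cc(OCc2ccccc2)cc(OCc2ccccc2)c1)c1c(Br)cc(OCc2ccccc2)cc1OCc1ccc(OCc2ccccc2)cc1 | intermediate
9 | [4-(benzyloxy)-2-{[4-(benzyloxy)phenyl]methoxy}-6-bromophenyl][3,5-bis(benzyloxy)phenyl]methanone | O=C(c1cc(OCc2ccccc2)cc(OCc2ccccc2)c1)c1c(Br)cc(OCc2ccccc2)cc1OCc1ccc(OCc2ccccc2)cc1 | intermediate
10 | hydrazone of 9 (E/Z mixture) | NN=C(c1cc(OCc2ccccc2)cc(OCc2ccccc2)c1)c1c(Br)cc(OCc2ccccc2)cc1OCc1ccc(OCc2ccccc2)cc1 | intermediate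
11 | diaryldiazomethane from 10 | [N-]=[N+]=C(c1cc(OCc2ccccc2)cc(OCc2ccccc2)c1)c1c(Br)cc(OCc2ccccc2)cc1OCc1ccc(OCc2ccccc2)cc1 | intermediate
12 | (2R,3S)-cis-6-(benzyloxy)-2-[4-(benzyloxy)phenyl]-3-[3,5-bis(benzyloxy)phenyl]-4-bromo-2,3-dihydro-1-benzofuran | Brc1cc(OCc2ccccc2)cc2c1[C@H](c1cc(OCc3ccccc3)cc(OCc3ccccc3)c1)[C@H](c1ccc(OCc3ccccc3)cc1)O2 | intermediate
13 | (2S,3S)-trans-6-(benzyloxy)-2-[4-(benzyloxy)phenyl]-3-[3,5-bis(benzyloxy)phenyl]-4-bromo-2,3-dihydro-1-benzofuran | Brc1cc(OCc2ccccc2)cc2c1[C@H](c1cc(OCc3ccccc3)cc(OCc3ccccc3)c1)[C@@H](c1ccc(OCc3ccccc3)cc1)O2 | intermediate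
14 | 4-(benzyloxy)benzaldehyde | O=Cc1ccc(OCc2ccccc2)cc1 | starting material
15 | 1-(benzyloxy)-4-ethenylbenzene | C=Cc1ccc(OCc2ccccc2)cc1 | intermediate
16 | (2S,3S)-penta-O-benzyl-ε-viniferin (4-{(E)-2-[4-(benzyloxy)phenyl]ethenyl} analogue of 13) | c1ccccc1COc1ccc(/C=C/c2cc(OCc3ccccc3)cc3c2[C@H](c2cc(OCc4ccccc4)cc(OCc4ccccc4)c2)[C@@H](c2ccc(OCc4ccccc4)cc2)O3)cc1 | intermediate
17 | threo-1,2-diol of 16 (both facial isomers; new carbinol centres not assigned) | c1ccccc1COc1ccc(C(O)C(O)c2cc(OCc3ccccc3)cc3c2[C@H](c2cc(OCc4ccccc4)cc(OCc4ccccc4)c2)[C@@H](c2ccc(OCc4ccccc4)cc2)O3)cc1 | intermediate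
18 | (7aS,8aS,7bS)-penta-O-benzylampelopsin A-type alcohol (8b-OH, both epimers) | c1ccccc1COc1ccc([C@H]2c3c(OCc4ccccc4)cc(OCc4ccccc4)cc3[C@H]3c4c(cc(OCc5ccccc5)cc4C2O)O[C@@H]3c2ccc(OCc4ccccc4)cc2)cc1 | intermediate
19 | (7aS,8aS,7bS)-8b-ketone of 18 | c1ccccc1COc1ccc([C@H]2c3c(OCc4ccccc4)cc(OCc4ccccc4)cc3[C@H]3c4c(cc(OCc5ccccc5)cc4C2=O)O[C@@H]3c2ccc(OCc4ccccc4)cc2)cc1 | intermediate
20 | 2,4-dibromophenol | Oc1ccc(Br)cc1Br | starting material
21 | 1-(benzyloxy)-2,4-dibromobenzene | Brc1ccc(OCc2ccccc2)c(Br)c1 | intermediate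
22 | [2-(benzyloxy)-5-bromophenyl]lithium | [Li]c1cc(Br)ccc1OCc1ccccc1 | intermediate
23 | [2-(benzyloxy)-5-bromophenyl]cerium dichloride | Cl[Ce](Cl)c1cc(Br)ccc1OCc1ccccc1 | intermediate
24 | 8b-[2-(benzyloxy)-5-bromophenyl]-8b-hydroxy tetracycle (7aS,8aS,7bS; 8b not assigned) | c1ccccc1COc1ccc([C@H]2c3c(OCc4ccccc4)cc(OCc4ccccc4)cc3[C@H]3c4c(cc(OCc5ccccc5)cc4C2(O)c2cc(Br)ccc2OCc2ccccc2)O[C@@H]3c2ccc(OCc4ccccc4)cc2)cc1 | intermediate
25 | (7aS,8aS,7bS,8bS)-8b-[2-(benzyloxy)-5-bromophenyl] tetracycle | c1ccccc1COc1ccc([C@H]2c3c(OCc4ccccc4)cc(OCc4ccccc4)cc3[C@H]3c4c(cc(OCc5ccccc5)cc4[C@H]2c2cc(Br)ccc2OCc2ccccc2)O[C@@H]3c2ccc(OCc4ccccc4)cc2)cc1 | intermediate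
26 | aryllithium from 25 (Li in place of Br) | c1ccccc1COc1ccc([C@H]2c3c(OCc4ccccc4)cc(OCc4ccccc4)cc3[C@H]3c4c(cc(OCc5ccccc5)cc4[C@H]2c2cc([Li])ccc2OCc2ccccc2)O[C@@H]3c2ccc(OCc4ccccc4)cc2)cc1 | intermediate
27 | west aldehyde, 4-(benzyloxy)-3-[(7aS,8aS,7bS,8bS)-tetracycl-8b-yl]benzaldehyde | c1ccccc1COc1ccc([C@H]2c3c(OCc4ccccc4)cc(OCc4ccccc4)cc3[C@H]3c4c(cc(OCc5ccccc5)cc4[C@H]2c2cc(C=O)ccc2OCc2ccccc2)O[C@@H]3c2ccc(OCc4ccccc4)cc2)cc1 | intermediate
28 | ethyl 2-[(2S,3S)-dihydrobenzofuran-4-yl]acetate (CH2CO2Et in place of Br in 13) | CCOC(=O)Cc1cc(OCc2ccccc2)cc2c1[C@H](c1cc(OCc3ccccc3)cc(OCc3ccccc3)c1)[C@@H](c1ccc(OCc3ccccc3)cc1)O2 | intermediate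
29 | east acid, 2-[(2S,3S)-dihydrobenzofuran-4-yl]acetic acid | OC(=O)Cc1cc(OCc2ccccc2)cc2c1[C@H](c1cc(OCc3ccccc3)cc(OCc3ccccc3)c1)[C@@H](c1ccc(OCc3ccccc3)cc1)O2 | intermediate
30 | dilithium enediolate of 29 | [Li+].[Li+].[O-]C([O-])=Cc1cc(OCc2ccccc2)cc2c1[C@H](c1cc(OCc3ccccc3)cc(OCc3ccccc3)c1)[C@@H](c1ccc(OCc3ccccc3)cc1)O2 | intermediate
31 | anti-3-hydroxy-2-(east aryl)-3-(west aryl)propanoic acid (both anti isomers; new centres not assigned) | c1ccccc1COc1ccc([C@H]2c3c(OCc4ccccc4)cc(OCc4ccccc4)cc3[C@H]3c4c(cc(OCc5ccccc5)cc4[C@H]2c2cc(C(O)C(C(=O)O)c4cc(OCc5ccccc5)cc5c4[C@H](c4cc(OCc6ccccc6)cc(OCc6ccccc6)c4)[C@@H](c4ccc(OCc6ccccc6)cc4)O5)ccc2OCc2ccccc2)O[C@@H]3c2ccc(OCc4ccccc4)cc2)cc1 | intermediate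
32 | trans-3,4-diaryl-oxetan-2-one from 31 | c1ccccc1COc1ccc([C@H]2c3c(OCc4ccccc4)cc(OCc4ccccc4)cc3[C@H]3c4c(cc(OCc5ccccc5)cc4[C@H]2c2cc(C6OC(=O)C6c4cc(OCc5ccccc5)cc5c4[C@H](c4cc(OCc6ccccc6)cc(OCc6ccccc6)c4)[C@@H](c4ccc(OCc6ccccc6)cc4)O5)ccc2OCc2ccccc2)O[C@@H]3c2ccc(OCc4ccccc4)cc2)cc1 | intermediate
33 | deca-O-benzyl derivative of the target | c1ccccc1COc1ccc([C@H]2c3c(OCc4ccccc4)cc(OCc4ccccc4)cc3[C@H]3c4c(cc(OCc5ccccc5)cc4[C@H]2c2cc(/C=C/c4cc(OCc5ccccc5)cc5c4[C@H](c4cc(OCc6ccccc6)cc(OCc6ccccc6)c4)[C@@H](c4ccc(OCc6ccccc6)cc4)O5)ccc2OCc2ccccc2)O[C@@H]3c2ccc(OCc4ccccc4)cc2)cc1 | intermediate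
34 | target, (7aS,8aS,7bS,8bS) west core with (2S,3S) east dihydrobenzofuran and E-stilbene | Oc1ccc([C@H]2c3c(O)cc(O)cc3[C@H]3c4c(cc(O)cc4[C@H]2c2cc(/C=C/c4cc(O)cc5c4[C@H](c4cc(O)cc(O)c4)[C@@H](c4ccc(O)cc4)O5)ccc2O)O[C@@H]3c2ccc(O)cc2)cc1 | target

## Step count and risks

Total steps: 23. Longest linear sequence: 19 (steps 1–9, 11–14, 16–18, 21–23).

Most likely to fail, first: step 8. The diaryldiazomethane carries two ortho substituents, and both the insertion yield and the sense of induction are untested on this substrate. The fallback sets out from 4 and comes back at 13.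
- Addition of excess 7 to 4 gives the racemic diol 5-(benzyloxy)-2-{[3,5-bis(benzyloxy)phenyl](hydroxy)methyl}-3-bromophenol F1.
- NaO2SC6H4CH3 with catalytic TsOH turns it into the sulfone 5-(benzyloxy)-2-{[3,5-bis(benzyloxy)phenyl](4-methylbenzenesulfonyl)methyl}-3-bromophenol F2.
- Separately, 5 and tetrahydrothiophene give 1-{[4-(benzyloxy)phenyl]methyl}thiolan-1-ium chloride F3.
- Cs2CO3 in CH2Cl2 converts F3 into the sulfonium ylide F4 and F2 into the ortho-quinone methide F5. Conjugate addition of the ylide and ring closure of the phenoxide give the racemic trans-dihydrobenzofuran F6.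
- Preparative chiral SFC of F6 delivers 13, with the absolute configuration read from the bromine anomalous dispersion in an X-ray structure.

Second: step 13. A pinacol-type hydride shift may outrun the seven-membered ring closure. The fallback sets out from 16 and comes back at 19.
- NBS in CH2Cl2 at -78 °C forms the bromonium ion of the stilbene, which ring A captures at C7b to give the (7aS,8aS,7bS)-8b-bromo tetracycle F7.
- Kornblum oxidation (AgBF4, DMSO, then Et3N) converts F7 directly into 19.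

Third: step 17. The cation may lose the C7b proton to a tetra-aryl alkene and scramble C7b, or take hydride from the wrong face. The fallback sets out from 24 and comes back at 25.
- Acylation with methyl chlorooxoacetate and DMAP gives the methyl oxalate of 24 F8.
- CsOH hydrolysis gives the caesium oxalate of 24 F9.
- Under blue light with Ir[dF(CF3)ppy]2(dtbbpy)PF6, F9 loses two CO2 to a tertiary benzylic radical. This radical takes a hydrogen atom from 1,4-cyclohexadiene (thiol co-catalyst) anti to the C7b aryl and gives 25 without any cationic intermediate.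

Further compounds
F1 | step 8 | racemic 5-(benzyloxy)-2-{[3,5-bis(benzyloxy)phenyl](hydroxy)methyl}-3-bromophenol | OC(c1cc(OCc2ccccc2)cc(OCc2ccccc2)c1)c1c(Br)cc(OCc2ccccc2)cc1O
F2 | step 8 | racemic 5-(benzyloxy)-2-{[3,5-bis(benzyloxy)phenyl](4-methylbenzenesulfonyl)methyl}-3-bromophenol | Cc1ccc(S(=O)(=O)C(c2cc(OCc3ccccc3)cc(OCc3ccccc3)c2)c2c(Br)cc(OCc3ccccc3)cc2O)cc1
F3 | step 8 | 1-{[4-(benzyloxy)phenyl]methyl}thiolan-1-ium chloride | [Cl-].c1ccccc1COc1ccc(C[S+]2CCCC2)cc1
F4 | step 8 | sulfonium ylide from F3 | c1ccccc1COc1ccc([CH-][S+]2CCCC2)cc1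
F5 | step 8 | ortho-quinone methide, 3-(benzyloxy)-6-{[3,5-bis(benzyloxy)phenyl]methylidene}-5-bromocyclohexa-2,4-dien-1-one | O=C1C=C(OCc2ccccc2)C=C(Br)C1=Cc1cc(OCc2ccccc2)cc(OCc2ccccc2)c1
F6 | step 8 | racemic trans-dihydrobenzofuran (13 with its enantiomer, 1:1) | Brc1cc(OCc2ccccc2)cc2c1[C@H](c1cc(OCc3ccccc3)cc(OCc3ccccc3)c1)[C@@H](c1ccc(OCc3ccccc3)cc1)O2.Brc1cc(OCc2ccccc2)cc2c1[C@@H](c1cc(OCc3ccccc3)cc(OCc3ccccc3)c1)[C@H](c1ccc(OCc3ccccc3)cc1)O2
F7 | step 13 | (7aS,8aS,7bS)-8b-bromo tetracycle (both 8b epimers) | c1ccccc1COc1ccc([C@H]2c3c(OCc4ccccc4)cc(OCc4ccccc4)cc3[C@H]3c4c(cc(OCc5ccccc5)cc4C2Br)O[C@@H]3c2ccc(OCc4ccccc4)cc2)cc1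
F8 | step 17 | methyl oxalate of 24 | c1ccccc1COc1ccc([C@H]2c3c(OCc4ccccc4)cc(OCc4ccccc4)cc3[C@H]3c4c(cc(OCc5ccccc5)cc4C2(OC(=O)C(=O)OC)c2cc(Br)ccc2OCc2ccccc2)O[C@@H]3c2ccc(OCc4ccccc4)cc2)cc1
F9 | step 17 | caesium oxalate of 24 | [Cs+].c1ccccc1COc1ccc([C@H]2c3c(OCc4ccccc4)cc(OCc4ccccc4)cc3[C@H]3c4c(cc(OCc5ccccc5)cc4C2(OC(=O)C([O-])=O)c2cc(Br)ccc2OCc2ccccc2)O[C@@H]3c2ccc(OCc4ccccc4)cc2)cc1
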